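## Retrosynthetic overview

1. Furan C5–quinone bond (made last): the furan already carrying its ester is joined to 1,4-benzoquinone by C–H borylation and oxidative coupling. The quinone never needs a mask.
2. Ester C–O bond: the isovalerate is made from a silyl ether with retention at carbon.
3. Key C–C bond (carbinol carbon to prenyl CH2): the formyl carbon of furan-3-carbaldehyde becomes a chiral α-siloxyalkylcopper nucleophile by silylcupration and [1,2]-Brook shift. It is joined to the electrophilic π-prenylpalladium from a prenyl carbonate. Two acceptor carbons are coupled, the prenyl group comes out linear, and the (R) centre is set in the same event.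
4. Rings: none is built. The furan enters intact with furan-3-carbaldehyde at the start, and the quinone ring enters intact with benzoquinone at the end.

The target stereocentre is (R), with priorities O > furyl C > CH2 > H.

Assumption: the (4S,5S) carbene ligand is taken to give the (R) product, and 4 and 5 are drawn for retention in both the silyl shift and the copper-to-palladium transfer. The sense is checked on the first run, and the equally available (4R,5R) antipode is used if it proves opposite.

## Route

Step 1
Reactants: 1 prenol (3-methylbut-2-en-1-ol)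
Product: 2 tert-butyl (3-methylbut-2-en-1-yl) carbonate
Conditions: Boc2O (1.1 equiv), Bu4NHSO4 (5 mol %), 30% aq NaOH, CH2Cl2, 0 °C to rt
Reagents that add atoms: di-tert-butyl dicarbonate, CC(C)(C)OC(=O)OC(=O)OC(C)(C)C
Why: Phase-transfer O-acylation (Boc carbonate formation), chosen because ionisation of this carbonate by zerovalent palladium releases CO2 and the tert-butoxide that the copper cycle of step 2 needs, with no β-hydrogen that could give palladium hydrides.

Step 2
Reactants: 3 furan-3-carbaldehyde; 2 tert-butyl (3-methylbut-2-en-1-yl) carbonate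
Product: 6 (R)-{[1-(furan-3-yl)-4-methylpent-3-en-1-yl]oxy}(dimethyl)phenylsilane, via α-silyl copper alkoxide 4 (not isolated), via α-siloxyalkylcopper 5 (not isolated)
Conditions: PhMe2Si–Bpin (1.3 equiv), CuCl (10 mol %), (4S,5S)-1,3-bis(2-isopropylphenyl)-4,5-diphenyl-4,5-dihydroimidazolium BF4 (11 mol %), NaOtBu (25 mol %), Pd2(dba)3 (2.5 mol %), dppf [1,1'-bis(diphenylphosphino)ferrocene] (6 mol %), 2 (1.5 equiv), toluene, 30 °C
Reagents that add atoms: (dimethylphenylsilyl)boronic acid pinacol ester, C[Si](C)(c1ccccc1)B1OC(C)(C)C(C)(C)O1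
Why: Synergistic Cu/Pd reductive umpolung allylation, in which the chiral carbene–silylcopper adds face-selectively to the C=O of 3 to give 4, a [1,2]-Brook rearrangement turns the former carbonyl carbon into the configurationally defined nucleophile 5, and stereospecific transfer of 5 to the π-prenylpalladium from 2 (Tsuji–Trost ionisation) with reductive elimination at the unhindered CH2 terminus gives the linear prenyl product with the (R) centre set by the carbene ligand; this extends the known aromatic aldehyde/allyl carbonate coupling to a furyl aldehyde and a prenyl carbonate.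

Step 3
Reactants: 6 (R)-{[1-(furan-3-yl)-4-methylpent-3-en-1-yl]oxy}(dimethyl)phenylsilane; 7 3-methylbutanoic (isovaleric) anhydride
Product: 9 (R)-1-(furan-3-yl)-4-methylpent-3-en-1-yl 3-methylbutanoate, via furyl carbinol 8 (not isolated)
Conditions: Et3N·3HF (0.5 equiv), THF, 0 °C to rt; then Et3N (4 equiv), 4-(dimethylamino)pyridine (10 mol %), 7 (1.5 equiv), 0 °C to rt
Reagents that add atoms: 3-methylbutanoic anhydride 7, CC(C)CC(=O)OC(=O)CC(C)C
Why: Fluoride desilylation followed by DMAP-catalysed acyl transfer in one flask breaks only Si–O and O–H bonds, so the C–O bond and the (R) configuration are retained, and the near-neutral medium avoids ionisation of the furyl carbinol.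

Step 4
Reactants: 9 (R)-1-(furan-3-yl)-4-methylpent-3-en-1-yl 3-methylbutanoate; 10 1,4-benzoquinone
Product: 13 (R)-1-[5-(3,6-dioxocyclohexa-1,4-dien-1-yl)furan-3-yl]-4-methylpent-3-en-1-yl 3-methylbutanoate, via furyl boronate 11 (not isolated), via furyl hydroquinone 12 (not isolated)
Conditions: [Ir(OMe)(cod)]2 (1.5 mol %), 4,4'-di-tert-butyl-2,2'-bipyridine (3 mol %), B2pin2 (0.55 equiv), THF, rt; evaporate; then 10 (3.5 equiv), Pd(OCOCF3)2 (10 mol %), acetone–H2O 9:1, rt
Reagents that add atoms: bis(pinacolato)diboron, CC1(C)OB(OC1(C)C)B1OC(C)(C)C(C)(C)O1 (it supplies the boryl group of 11, which is lost again before 13)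
Why: Sterically governed Ir-catalysed C–H borylation takes the open α-C–H (C5) rather than C2 next to the branched side chain, and a divalent-palladium-catalysed oxidative boron-Heck/conjugate addition of 11 to benzoquinone then gives 12, which excess 10 oxidises to the more electron-rich quinone 13, with the ester, the trisubstituted alkene and the stereocentre untouched.

## Compound list

| No. | Name | SMILES | Role |
|---|---|---|---|
| 1 | prenol (3-methylbut-2-en-1-ol) | CC(C)=CCO | starting material |
| 2 | tert-butyl (3-methylbut-2-en-1-yl) carbonate | CC(C)=CCOC(=O)OC(C)(C)C | intermediate |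
| 3 | furan-3-carbaldehyde | O=Cc1ccoc1 | starting material |
| 4 | carbene-ligated copper (R)-(dimethylphenylsilyl)(furan-3-yl)methoxide (carbene ligand left out of the SMILES) | C[Si](C)(c1ccccc1)[C@@H](O[Cu])c1ccoc1 | intermediate |
| 5 | carbene-ligated (R)-[(dimethylphenylsilyl)oxy](furan-3-yl)methylcopper (carbene ligand left out of the SMILES) | [Cu][C@@H](O[Si](C)(C)c1ccccc1)c1ccoc1 | intermediate |
| 6 | (R)-{[1-(furan-3-yl)-4-methylpent-3-en-1-yl]oxy}(dimethyl)phenylsilane | CC(C)=CC[C@@H](O[Si](C)(C)c1ccccc1)c1ccoc1 | intermediate |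
| 7 | 3-methylbutanoic anhydride | CC(C)CC(=O)OC(=O)CC(C)C | starting material |
| 8 | (R)-1-(furan-3-yl)-4-methylpent-3-en-1-ol | CC(C)=CC[C@@H](O)c1ccoc1 | intermediate |
| 9 | (R)-1-(furan-3-yl)-4-methylpent-3-en-1-yl 3-methylbutanoate | CC(C)=CC[C@@H](OC(=O)CC(C)C)c1ccoc1 | intermediate |
| 10 | 1,4-benzoquinone | O=C1C=CC(=O)C=C1 | starting material |
| 11 | (R)-4-methyl-1-[5-(4,4,5,5-tetramethyl-1,3,2-dioxaborolan-2-yl)furan-3-yl]pent-3-en-1-yl 3-methylbutanoate | CC(C)=CC[C@@H](OC(=O)CC(C)C)c1coc(B2OC(C)(C)C(C)(C)O2)c1 | intermediate |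
| 12 | (R)-1-[5-(2,5-dihydroxyphenyl)furan-3-yl]-4-methylpent-3-en-1-yl 3-methylbutanoate | CC(C)=CC[C@@H](OC(=O)CC(C)C)c1coc(-c2cc(O)ccc2O)c1 | intermediate |
| 13 | (R)-1-[5-(3,6-dioxocyclohexa-1,4-dien-1-yl)furan-3-yl]-4-methylpent-3-en-1-yl 3-methylbutanoate | CC(C)=CC[C@@H](OC(=O)CC(C)C)c1coc(C2=CC(=O)C=CC2=O)c1 | target |

## Step count

- Total steps: 4.
- Longest linear sequence: 4 (1 → 2 → 6 → 9 → 13).
- From furan-3-carbaldehyde the sequence is 3 steps.

## Steps most likely to fail

**Step 2.**
- The 3-furyl group stabilises negative charge less well than phenyl, so the Brook shift may stall at the α-hydroxysilane stage.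
- Silylcopper may intercept the π-prenylpalladium directly.
- The linear/branched ratio and the ee are untested for this substrate pair.

The fallback sets out from 3 and uses a stoichiometric acyl anion with a separate asymmetric reduction. Propane-1,3-dithiol with BF3·OEt2 (CH2Cl2, 0 °C) gives 2-(furan-3-yl)-1,3-dithiane F1. Treatment with n-BuLi (THF, −78 °C) and then prenyl bromide gives 2-(furan-3-yl)-2-(3-methylbut-2-en-1-yl)-1,3-dithiane F2. MeI and CaCO3 in aqueous MeCN unmask 1-(furan-3-yl)-4-methylpent-3-en-1-one F3. Reduction follows with catecholborane and (S)-2-methyl-CBS-oxazaborolidine [(S)-1-methyl-3,3-diphenyltetrahydro-1H,3H-pyrrolo[1,2-c][1,3,2]oxazaborole] in toluene at −78 °C. With furyl as the large group, this gives the (R) alcohol. The fallback comes back to the route at 8, which goes into the acylation half of step 3.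

**Step 4.**
- The 2-furyl boronate 11 may protodeboronate, which returns 9.
- The pinacol ester may transmetalate too slowly.
- A second furylation of 13 may compete.

The fallback sets out from 11 and carries the quinone in masked form. Suzuki–Miyaura coupling with 2-bromo-1,4-dimethoxybenzene (PdCl2(dppf), K3PO4, dioxane–H2O, 60 °C) gives (R)-1-[5-(2,5-dimethoxyphenyl)furan-3-yl]-4-methylpent-3-en-1-yl 3-methylbutanoate F4. Oxidative demethylation with (NH4)2Ce(NO3)6 (MeCN–H2O, 0 °C) comes back to the route at 13.

**Step 3.**
- The free furyl carbinol 8 may ionise, eliminate or lose ee in the one-flask sequence.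
- Residual fluoride may consume the anhydride.

The fallback sets out from 6 and never frees the alcohol. 3-Methylbutanoyl fluoride F5 is made from 3-methylbutanoic acid with cyanuric fluoride and pyridine. It is combined with 6 and catalytic Bu4N[Ph3SiF2] in THF at 0 °C. This silyl ether/acyl fluoride exchange is driven by Si–F bond formation and comes back to the route at 9.

## Further compounds

F1 | step 2 | 2-(furan-3-yl)-1,3-dithiane | C1CSC(SC1)c1ccoc1
F2 | step 2 | 2-(furan-3-yl)-2-(3-methylbut-2-en-1-yl)-1,3-dithiane | CC(C)=CCC1(SCCCS1)c1ccoc1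
F3 | step 2 | 1-(furan-3-yl)-4-methylpent-3-en-1-one | CC(C)=CCC(=O)c1ccoc1
F4 | step 4 | (R)-1-[5-(2,5-dimethoxyphenyl)furan-3-yl]-4-methylpent-3-en-1-yl 3-methylbutanoate | CC(C)=CC[C@@H](OC(=O)CC(C)C)c1coc(-c2cc(OC)ccc2OC)c1
F5 | step 3 | 3-methylbutanoyl fluoride | CC(C)CC(F)=O
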